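**Plan**
- Retrosynthesis: the 4'-O–Si bond is cut first, then the C8–prenyl bond (traced back through a para-Claisen shift to a prenyl ether on O5), then the O5–CH3 bond of a 5,6,7-trimethoxyflavanone, and last C2–C3 and C4–C4a together.
- The last cut is a polar [4+2] addition: an aryl oxocarbenium ion ArO+=CH–Ar' (O1=C2 conjugated with C8a=C4a of ring A) takes up ethoxyethyne as a ketene equivalent. Its precursor is the bis(3,4,5-trimethoxyphenyl) acetal of 4-silyloxybenzaldehyde.
- Enabling feature: in the 3,4,5-trimethoxyphenoxy unit the future C4a lies between O1 and the 5-methoxy oxygen and para to the 7-methoxy oxygen, and the two ortho carbons are equivalent, so ring C can close at one position only. The second aryloxy group is the activating group (it leaves as the phenol) and the ethyl enol ether is the masked C4 ketone.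
- Forward: ring B aldehyde and ring A phenol are joined as the acetal, and ring C arises in the key step. The new C4=O then directs cleavage of the peri 5-OMe, and the freed 5-OH carries prenyl to C8 (its para position) by two [3,3] shifts.
- Stereochemistry: C2 (S) is set in the key step by the chiral counteranion of a Brønsted acid. All later steps avoid base so that ring C does not open.

Key step: step 4

Assumption: the sense of induction by the chiral acid in step 4 cannot be derived from precedent; whichever enantiomer of the acid leads to the 2S series is used, as judged from the first run.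

**Step 1**
Reactants: 1 4-hydroxybenzaldehyde
Product: 2 4-(triisopropylsilyloxy)benzaldehyde
Conditions: TIPSCl, imidazole, DMF, rt
Reagents that add atoms: triisopropylsilyl chloride, CC(C)[Si](Cl)(C(C)C)C(C)C
Why: Silyl ether formation on a phenol; the bulky aryl silyl ether should survive phenoxide, strong acid at low temperature, BCl3 and Mitsunobu conditions, and comes off at the end without base.

**Step 2**
Reactants: 2 4-(triisopropylsilyloxy)benzaldehyde
Product: 3 [4-(dichloromethyl)phenoxy]triisopropylsilane
Conditions: (COCl)2, Ph3PO (10 mol%), CHCl3, rt; volatiles removed, crude used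
Reagents that add atoms: oxalyl chloride, ClC(=O)C(Cl)=O
Why: Appel-type deoxydichlorination of an aldehyde by a catalytic chlorophosphonium salt; the medium is neutral, the by-products are gases, and the silyl ether should be untouched.

**Step 3**
Reactants: 3 [4-(dichloromethyl)phenoxy]triisopropylsilane; 4 3,4,5-trimethoxyphenol
Product: 6 {4-[bis(3,4,5-trimethoxyphenoxy)methyl]phenoxy}triisopropylsilane, via α-chloro ether 5 (not isolated)
Conditions: 4 (2.2 equiv), KOt-Bu (2.2 equiv), THF, 0 °C; then 3, DMF, 0 °C → rt
Reagents that add atoms: none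
Why: Double Williamson-type substitution; the α-chloro ether 5 ionises easily and should be captured at oxygen by the second phenoxide, and the basic medium excludes Friedel–Crafts C-alkylation of the electron-rich ring.

**Step 4**
Reactants: 6 {4-[bis(3,4,5-trimethoxyphenoxy)methyl]phenoxy}triisopropylsilane; 7 ethoxyethyne
Product: 10 (S)-5,6,7-trimethoxy-2-[4-(triisopropylsilyloxy)phenyl]chroman-4-one, via aryl oxocarbenium ion 8 (not isolated), via 4-ethoxy-2H-chromene 9 (not isolated)
Conditions: 7 (3 equiv), 3,3'-bis(2,4,6-triisopropylphenyl)-1,1'-binaphthalene-2,2'-diyl N-triflylphosphoramide (C51H57F3NO5PS, 5 mol%) of the handedness that delivers (S)-10, 4 Å MS, toluene/CH2Cl2, −60 °C, slow addition of 6; then 1 M HCl, THF, 0 °C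
Reagents that add atoms: water, O
Why: Proposed new method: the chiral acid protonates one aryloxy oxygen of 6 and 3,4,5-trimethoxyphenol leaves, so that the aryl oxocarbenium ion 8 (a cationic 2-oxadiene, C4a=C8a–O1=C2) is paired with the chiral phosphoramide anion; the CH terminus of ethoxyethyne 7 adds to C2, the ethoxyketenium ion so formed is captured at once by the ring A carbon ortho to O1, and loss of the ring proton returns the acid and leaves enol ether 9. The closest known reaction types are the oxa-Povarov reaction of aryl oxocarbenium ions with alkenes under SnCl4, the chiral-acid Povarov reaction of N-aryl iminium ions, chiral-counteranion additions of π-nucleophiles to oxocarbenium ions and the acid-promoted arene cyclisation of ketenium ions made from ynol ethers; an ynol ether as the two-carbon partner and enantiocontrol in the oxygen series have not been shown. Ring C closes by a 6-exo-dig Friedel–Crafts attack of C4a on the sp carbon C4, so the whole is a stepwise polar [4+2] cycloaddition that makes C2–C3 first and C4–C4a second. C2 is the only new stereocenter and should be fixed in the first, irreversible C–C bond formation by the face of 8 that the chiral anion leaves open. The step needs capture of the ketenium ion by carbon (six-membered ring) and not by O1 (a four-membered oxete that would open to a cinnamate), and attack of the alkyne and not of a second arene on 8: the first is secured by C4a, which lies between O1 and 5-OMe and para to 7-OMe, the second by excess 7 and slow addition of 6, while regiochemistry is no issue because both ortho carbons of the symmetric aryloxy group and both aryloxy groups of 6 are equivalent. Dilute aqueous acid then protonates C3 of 9 and water replaces ethanol at C4, which should give ketone 10 without touching C2.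

**Step 5**
Reactants: 10 (S)-5,6,7-trimethoxy-2-[4-(triisopropylsilyloxy)phenyl]chroman-4-one
Product: 12 (S)-5-hydroxy-6,7-dimethoxy-2-[4-(triisopropylsilyloxy)phenyl]chroman-4-one, via dichloroboron chelate 11 (not isolated)
Conditions: BCl3 (1.5 equiv), CH2Cl2, −78 → −20 °C; then H2O
Reagents that add atoms: none
Why: Chelation-controlled Lewis acid ether cleavage; boron is held between C4=O and O5, so only the peri methoxy group should be demethylated, while the 6- and 7-methoxy groups and the hindered aryl silyl ether cannot chelate and should remain.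

**Step 6**
Reactants: 12 (S)-5-hydroxy-6,7-dimethoxy-2-[4-(triisopropylsilyloxy)phenyl]chroman-4-one; 13 3-methylbut-2-en-1-ol
Product: 14 (S)-6,7-dimethoxy-5-[(3-methylbut-2-en-1-yl)oxy]-2-[4-(triisopropylsilyloxy)phenyl]chroman-4-one
Conditions: PPh3, DIAD, THF, 0 °C → rt
Reagents that add atoms: none
Why: Mitsunobu etherification of the only free hydroxyl; the neutral conditions should keep ring C closed and C2 intact, which base-mediated alkylation of a flavanone would put at risk.

**Step 7**
Reactants: 14 (S)-6,7-dimethoxy-5-[(3-methylbut-2-en-1-yl)oxy]-2-[4-(triisopropylsilyloxy)phenyl]chroman-4-one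
Product: 17 (S)-5-hydroxy-6,7-dimethoxy-8-(3-methylbut-2-en-1-yl)-2-[4-(triisopropylsilyloxy)phenyl]chroman-4-one, via ortho-dienone 15 (not isolated), via para-dienone 16 (not isolated)
Conditions: Eu(fod)3 (trivalent europium; fod = 6,6,7,7,8,8,8-heptafluoro-2,2-dimethyloctane-3,5-dionate; 10 mol%), CHCl3, 60 °C
Reagents that add atoms: none
Why: Para-Claisen rearrangement (aromatic Claisen then Cope); europium chelated between C4=O and O5 should speed the first [3,3] shift to C6, where the methoxy group blocks tautomerisation, so a second [3,3] shift carries the group to C8 as a normal prenyl group and enolisation restores the phenol, with no base or new stereocenter involved.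

**Step 8**
Reactants: 17 (S)-5-hydroxy-6,7-dimethoxy-8-(3-methylbut-2-en-1-yl)-2-[4-(triisopropylsilyloxy)phenyl]chroman-4-one
Product: 18 (S)-5-hydroxy-2-(4-hydroxyphenyl)-6,7-dimethoxy-8-(3-methylbut-2-en-1-yl)chroman-4-one
Conditions: HF·pyridine, THF, 0 °C → rt
Reagents that add atoms: none
Why: Fluoride-mediated desilylation under weakly acidic conditions; no phenoxide is formed, so ring C should not open, and the prenyl double bond has no free ortho hydroxyl to cyclise onto.

**Compound list**
1 | 4-hydroxybenzaldehyde | O=Cc1ccc(O)cc1 | starting material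
2 | 4-(triisopropylsilyloxy)benzaldehyde | O=Cc1ccc(O[Si](C(C)C)(C(C)C)C(C)C)cc1 | intermediate
3 | [4-(dichloromethyl)phenoxy]triisopropylsilane | ClC(Cl)c1ccc(O[Si](C(C)C)(C(C)C)C(C)C)cc1 | intermediate
4 | 3,4,5-trimethoxyphenol | COc1cc(O)cc(OC)c1OC | starting material
5 | {4-[chloro(3,4,5-trimethoxyphenoxy)methyl]phenoxy}triisopropylsilane (racemic, not isolated) | COc1cc(OC(Cl)c2ccc(O[Si](C(C)C)(C(C)C)C(C)C)cc2)cc(OC)c1OC | intermediate
6 | {4-[bis(3,4,5-trimethoxyphenoxy)methyl]phenoxy}triisopropylsilane (achiral) | COc1cc(OC(Oc2cc(OC)c(OC)c(OC)c2)c2ccc(O[Si](C(C)C)(C(C)C)C(C)C)cc2)cc(OC)c1OC | intermediate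
7 | ethoxyethyne (ethoxyacetylene) | C#COCC | starting material
8 | (3,4,5-trimethoxyphenyl)[4-(triisopropylsilyloxy)benzylidene]oxonium, ion pair with the catalyst anion (not isolated) | COc1cc([O+]=Cc2ccc(O[Si](C(C)C)(C(C)C)C(C)C)cc2)cc(OC)c1OC | intermediate
9 | (S)-4-ethoxy-5,6,7-trimethoxy-2-[4-(triisopropylsilyloxy)phenyl]-2H-chromene (not isolated) | CCOC1=C[C@@H](c2ccc(O[Si](C(C)C)(C(C)C)C(C)C)cc2)Oc2cc(OC)c(OC)c(OC)c12 | intermediate
10 | (S)-5,6,7-trimethoxy-2-[4-(triisopropylsilyloxy)phenyl]chroman-4-one | COc1c(OC)c2c(cc1OC)O[C@H](c1ccc(O[Si](C(C)C)(C(C)C)C(C)C)cc1)CC2=O | intermediate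
11 | (S)-5-(dichloroboryloxy)-6,7-dimethoxy-2-[4-(triisopropylsilyloxy)phenyl]chroman-4-one, boron chelated to C4=O (not isolated) | COc1c(OB(Cl)Cl)c2c(cc1OC)O[C@H](c1ccc(O[Si](C(C)C)(C(C)C)C(C)C)cc1)CC2=O | intermediate
12 | (S)-5-hydroxy-6,7-dimethoxy-2-[4-(triisopropylsilyloxy)phenyl]chroman-4-one | COc1c(O)c2c(cc1OC)O[C@H](c1ccc(O[Si](C(C)C)(C(C)C)C(C)C)cc1)CC2=O | intermediate
13 | 3-methylbut-2-en-1-ol (prenol) | CC(C)=CCO | starting material
14 | (S)-6,7-dimethoxy-5-[(3-methylbut-2-en-1-yl)oxy]-2-[4-(triisopropylsilyloxy)phenyl]chroman-4-one | COc1c(OCC=C(C)C)c2c(cc1OC)O[C@H](c1ccc(O[Si](C(C)C)(C(C)C)C(C)C)cc1)CC2=O | intermediate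
15 | (2S)-6,7-dimethoxy-6-(2-methylbut-3-en-2-yl)-2-[4-(triisopropylsilyloxy)phenyl]-2,3-dihydrochromene-4,5(6H)-dione, either configuration at C6 (not isolated) | COC1(C(C)(C)C=C)C(=O)C2=C(C=C1OC)O[C@H](c1ccc(O[Si](C(C)C)(C(C)C)C(C)C)cc1)CC2=O | intermediate
16 | (2S)-6,7-dimethoxy-8-(3-methylbut-2-en-1-yl)-2-[4-(triisopropylsilyloxy)phenyl]-2,3-dihydrochromene-4,5(8H)-dione, either configuration at C8 (not isolated) | COC1=C(OC)C(CC=C(C)C)C2=C(C1=O)C(=O)C[C@@H](c1ccc(O[Si](C(C)C)(C(C)C)C(C)C)cc1)O2 | intermediate
17 | (S)-5-hydroxy-6,7-dimethoxy-8-(3-methylbut-2-en-1-yl)-2-[4-(triisopropylsilyloxy)phenyl]chroman-4-one | COc1c(O)c2c(c(CC=C(C)C)c1OC)O[C@H](c1ccc(O[Si](C(C)C)(C(C)C)C(C)C)cc1)CC2=O | intermediate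
18 | (S)-5-hydroxy-2-(4-hydroxyphenyl)-6,7-dimethoxy-8-(3-methylbut-2-en-1-yl)chroman-4-one | COc1c(O)c2c(c(CC=C(C)C)c1OC)O[C@H](c1ccc(O)cc1)CC2=O | target

**Step count**
Total steps: 8. Longest linear sequence: 8 steps (1 → 18).

**Steps most likely to fail**

1. Step 4 (proposed new method). What may go wrong: weak facial discrimination in the ion pair, capture of the oxocarbenium ion by a second arene instead of the alkyne, closure of the ketenium ion at oxygen, or acid-induced oligomerisation of the alkyne. The fallback uses known chemistry only, sets out from 4 and comes back at 10; it forms the C2–aryl bond instead.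
   - Friedel–Crafts acetylation of 4 (AcOH, BF3·OEt2, 90 °C) should give 1-(6-hydroxy-2,3,4-trimethoxyphenyl)ethanone F1.
   - Condensation with DMF dimethyl acetal (95 °C) should give (E)-3-(dimethylamino)-1-(6-hydroxy-2,3,4-trimethoxyphenyl)prop-2-en-1-one F2.
   - Acid (HCl, CH2Cl2, rt) should close this to 5,6,7-trimethoxy-4H-chromen-4-one F3.
   - Asymmetric conjugate addition of 4-hydroxyphenylboronic acid sets C2 and should give (S)-2-(4-hydroxyphenyl)-5,6,7-trimethoxychroman-4-one F4. Conditions: Pd(OCOCF3)2 (divalent palladium), 4-tert-butyl-2-(pyridin-2-yl)-4,5-dihydrooxazole in the enantiomeric form that gives 2S, NH4PF6, H2O, ClCH2CH2Cl, 60 °C.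
   - Silylation (TIPSCl, imidazole, DMF) then gives 10.

2. Step 7. What may go wrong: loss of configuration at C2 by reversible opening of ring C under Lewis acid at 60 °C, or a stalled second shift. The fallback sets out from 12, comes back at 17, and also bypasses step 6.
   - Iodination with N-iodosuccinimide (MeCN, 0 °C) at C8, the only free position of ring A and para to 5-OH, should give (S)-5-hydroxy-8-iodo-6,7-dimethoxy-2-[4-(triisopropylsilyloxy)phenyl]chroman-4-one F5.
   - Stille coupling with allyltributylstannane (Pd(PPh3)4, zerovalent palladium, DMF, 80 °C) should give (S)-8-allyl-5-hydroxy-6,7-dimethoxy-2-[4-(triisopropylsilyloxy)phenyl]chroman-4-one F6.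
   - Cross-metathesis with 2-methylbut-2-ene (second-generation Grubbs catalyst, CH2Cl2, 40 °C) should give 17.

3. Step 3. What may go wrong: C-alkylation of the ambident phenoxide, or hydrolysis of the dichloride before the second substitution. The fallback sets out from 2 and comes back at 6, through isolable intermediates that are stable to water.
   - Condensation of 2 with 1H-benzotriazole and SOCl2 (toluene, rt) should give 1-{chloro[4-(triisopropylsilyloxy)phenyl]methyl}-1H-benzotriazole F7.
   - One equivalent of potassium 3,4,5-trimethoxyphenoxide (THF, rt) replaces chloride and should give 1-{[4-(triisopropylsilyloxy)phenyl](3,4,5-trimethoxyphenoxy)methyl}-1H-benzotriazole F8.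
   - A second equivalent (DMF, 60 °C) replaces benzotriazolide and gives 6.

**Further compounds**
F1 | step 4 | 1-(6-hydroxy-2,3,4-trimethoxyphenyl)ethanone | CC(=O)c1c(O)cc(OC)c(OC)c1OC
F2 | step 4 | (E)-3-(dimethylamino)-1-(6-hydroxy-2,3,4-trimethoxyphenyl)prop-2-en-1-one | CN(C)/C=C/C(=O)c1c(O)cc(OC)c(OC)c1OC
F3 | step 4 | 5,6,7-trimethoxy-4H-chromen-4-one | COc1cc2occc(=O)c2c(OC)c1OC
F4 | step 4 | (S)-2-(4-hydroxyphenyl)-5,6,7-trimethoxychroman-4-one | COc1c(OC)c2c(cc1OC)O[C@H](c1ccc(O)cc1)CC2=O
F5 | step 7 | (S)-5-hydroxy-8-iodo-6,7-dimethoxy-2-[4-(triisopropylsilyloxy)phenyl]chroman-4-one | COc1c(O)c2c(c(I)c1OC)O[C@H](c1ccc(O[Si](C(C)C)(C(C)C)C(C)C)cc1)CC2=O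
F6 | step 7 | (S)-8-allyl-5-hydroxy-6,7-dimethoxy-2-[4-(triisopropylsilyloxy)phenyl]chroman-4-one | COc1c(O)c2c(c(CC=C)c1OC)O[C@H](c1ccc(O[Si](C(C)C)(C(C)C)C(C)C)cc1)CC2=O
F7 | step 3 | 1-{chloro[4-(triisopropylsilyloxy)phenyl]methyl}-1H-benzotriazole (racemic) | ClC(c1ccc(O[Si](C(C)C)(C(C)C)C(C)C)cc1)n1nnc2ccccc12
F8 | step 3 | 1-{[4-(triisopropylsilyloxy)phenyl](3,4,5-trimethoxyphenoxy)methyl}-1H-benzotriazole (racemic) | COc1cc(OC(c2ccc(O[Si](C(C)C)(C(C)C)C(C)C)cc2)n2nnc3ccccc32)cc(OC)c1OC
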